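The readings are calculated from invented constants, and the scatter is random.

I read each flask at 4.0 h and want its Pdt at that moment.

| flask | Sub | Ptn | Kat | remark | time |
|---|---|---|---|---|---|
| Wednesday's | 20 mM | 18 mM | 0.20 mM | run made earlier |  |
| Friday's | 20 mM | 9 mM | 0.20 mM | run made earlier |  |
| Monday's | 20 mM | 14 mM | 0.20 mM | run made earlier |  |
| Saturday's | 40 mM | 18 mM | 0.20 mM | run made earlier |  |
| birch | 20 mM | 18.0 mM (fed, over 1.5 h) | 0.20 mM | all else is in the flask from the start; the feed brings no volume worth counting | 4.0 h |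
| ash | 20 mM | 18.0 mM | 0.20 mM | everything together at the start | 4.0 h |
| elm | 20 mM (fed, over 1.5 h) | 18.0 mM | 0.20 mM | all else is in the flask from the start; the feed brings no volume worth counting | 4.0 h |

- Wednesday's (time / h: Pdt / %, Sub.Ptn / %): 0.200: 6.4, 28.0; 0.333: 7.0, 41.0; 0.667: 10.0, 55.8; 1.33: 12.5, 69.7; 2.50: 13.3, 75.3
- Friday's (time / h: Pdt / %, Sub.Ptn / %): 0.667: 5.2, 26.8; 1.33: 6.9, 32.7; 2.00: 9.6, 34.3; 2.50: 9.7, 35.2; 3.00: 9.8, 34.8
- Monday's (time / h: Pdt / %, Sub.Ptn / %): 0.667: 9.8, 44.1; 1.33: 10.1, 53.0; 2.00: 11.4, 55.3; 2.50: 11.0, 54.2; 3.00: 10.5, 56.4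
- Saturday's (time / h: Pdt / %, Sub.Ptn / %): 0.250: 7.5, 14.2; 0.833: 13.1, 24.1; 1.33: 14.6, 27.1; 2.50: 15.9, 26.0; 3.00: 17.6, 26.8

(scatter of a reading: 1 percentage point)



- the flask with the highest amount of Pdt, in percent of the Sub charged ("all alike" if they lie within 1.5 percentage points) (birch / ash / elm / all alike)
- final Pdt, as a percentage of the Sub charged, in birch
- final Pdt, as a percentage of the Sub charged, in ash
- final Pdt, as a percentage of the Sub charged, in elm

In Wednesday's run, Pdt and Sub.Ptn together reach 17.7 mM against 18 mM of Ptn charged, so each product takes one Ptn, and Ptn is the limiting reagent. Its loss looks pseudo-first-order, with a constant k of 1.97 h⁻¹ read at 0.667 h.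

I take the Pdt rate as a constant times Sub times Ptn. Two things slow it. Ptn's decay shrinks the whole course to the start rate held for 1/k, which is 0.508 h. Sub falls one for one with Ptn spent, and that multiplies by 0.550 in Wednesday's run. Dividing the Pdt rate by the Ptn loss removes time, and the integral gives Pdt = L·P·(S − P/2), with S and P the charges of Sub and Ptn.

Wednesday's last reading gives L = 0.0134 mM⁻¹, and Saturday's, at twice the Sub, gives 0.0126 mM⁻¹. I keep their mean 0.0130 mM⁻¹, the leak L: Pdt formed per Ptn spent, per mM of Sub standing.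

I then reckon ash at 12.9 %. Feeding Ptn leaves Sub against Ptn spent unchanged, so at constant k and with its Ptn spent I reckon birch the same. In elm Sub enters by the feed, and I put no figure on it.

The forecast says birch, with 14 % in birch, 13.5 % in ash and 5 % in elm: “Birch follows nearly the same Sub-versus-conversion path”. My birch figure is lower than its own.

Birch gives 19.3 %, ash 12.6 %, elm 2.85 %.

    Sub + Ptn + Kat → Sub.Ptn + Kat, rate k1*[Sub]*[Ptn]*[Kat]/(1 + ([Sub]/sat1)) (0.902 mM, k = 3390 M⁻² s⁻¹)
    Sub + Kat → Sub.Kat (k = 0.0109 M⁻¹ s⁻¹)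
    Sub + Ptn → Pdt (k = 0.00735 M⁻¹ s⁻¹)

Birch ends 6.4 percentage points above my reckoning, and at 1.50 h it holds 40.2 % of its Kat free and 59.8 % as Sub.Kat. Reckoned as if its whole Ptn charge were spent, although 7.49 % of that charge still stands at 4.00 h, birch's own leak comes to 0.0195 mM⁻¹, which is 1.50 times mine. In elm, over the first 1.50 h, I put the mean Sub of 1.61 mM in as the weight, and L gives 1.59 % of the Sub charged; elm's Pdt at that time stands at 2.06 %.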